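**Plan**

1. Target: 1-(5-hydroxy-7-methoxy-2,2-dimethyl-2H-chromen-6-yl)-3-phenylpropane-1,3-dione. Cuts, in retrosynthetic order: the CH2–C(=O)Ph bond of the diketone; the CH3–C(=O) and C6–C(=O) bonds of the resulting 6-acetyl group; both C2–CH3 bonds together with the O1–C2 bond of the pyran; last the 7-O–CH3 bond.
2. Enabling feature: in the pyran ring the fully substituted carbon C2 is bonded to the ring oxygen O1, to two methyls and to C3 of the cis C3=C4 double bond. A coumarin's lactone carbonyl carbon ends up with exactly this substitution once it has accepted two methyl groups. The ring-opened arene has OH on both carbons flanking the side chain and OMe opposite, so either phenol re-closes to the same chromenol.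
3. Forward order: the benzo-fused lactone is bought as 5,7-dihydroxycoumarin and 7-O-methylated. MeMgBr then opens the lactone ring and acid re-closes it as the 2,2-dimethyl-2H-pyran, the only ring made in the route. The C6 chain is then grown outward: CHO, CH(OH)CH3, C(=O)CH3, C(=O)CH2C(=O)Ph.
4. Stereochemistry: the target has no stereocentre. The cis ring alkene is carried over from the coumarin. The carbinol centre made in step 4 is racemic and is removed by oxidation in step 5.

Key step: step 2

Remark: the target is written as its 1,3-diketo tautomer, although the hydrogen-bonded enol form of the same compound is expected to predominate in solution; carbinol 10 is made and used as the racemate.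

Step 1
Reactants: 1 5,7-dihydroxycoumarin (5,7-dihydroxy-2H-chromen-2-one); 2 methyl iodide
Product: 3 5-hydroxy-7-methoxy-2H-chromen-2-one
Conditions: MeI (1.05 equiv), K2CO3 (1.0 equiv), acetone, rt
Reagents that add atoms: methyl iodide, CI
Why: Williamson ether synthesis with one equivalent each of base and electrophile should methylate the 7-OH, which is the more acidic phenol (para-quinoid conjugation of its phenoxide through C4a into the unsaturated lactone) and the less hindered one (the 5-OH is crowded by the peri H-4), leaving the 5-OH free.

Step 2
Reactants: 3 5-hydroxy-7-methoxy-2H-chromen-2-one; 4 methylmagnesium bromide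
Product: 7 7-methoxy-2,2-dimethyl-2H-chromen-5-ol, via ring-opened Z-enone 5 (not isolated), via Z-allylic alcohol 6 (not isolated)
Conditions: MeMgBr (5 equiv), THF, 0 °C to rt; then AcOH, 0 °C to rt
Reagents that add atoms: methylmagnesium bromide, C[Mg]Br
Why: One equivalent of MeMgBr deprotonates the 5-OH, a second adds to the lactone carbonyl C2 and the tetrahedral intermediate expels the O1 phenoxide to give the Z-enone 5, whose ketone takes a third equivalent to give the Z tertiary allylic alkoxide, protonated to 6 on quenching; both C2–CH3 bonds are made in this way. Acetic acid then ionises the tertiary allylic alcohol (equivalent to loss of water to the ortho-quinone methide) and a flanking phenol oxygen attacks the dimethyl-substituted terminus, a six-membered closure that is formally 6-endo or an oxa-6π electrocyclisation, which re-forms the O1–C2 bond. The closest known reaction type is the double addition of methyl Grignard or methyllithium reagents to coumarins followed by acid cyclodehydration to 2,2-dimethyl-2H-chromenes. No stereocentre is formed, and the cis C3=C4 geometry needed for closure is inherited from the lactone ring. The step needs 1,2- over 1,4-addition, which the hard methyl nucleophile and the C5 phenoxide (it feeds electron density through C4a towards C4) should secure; it needs no regiocontrol in the closure, because the ring-opened aryl group is 2,6-dihydroxy-4-methoxyphenyl, whose two phenols are related by a mirror plane.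

Step 3
Reactants: 7 7-methoxy-2,2-dimethyl-2H-chromen-5-ol; 8 paraformaldehyde
Product: 9 5-hydroxy-7-methoxy-2,2-dimethyl-2H-chromene-6-carbaldehyde
Conditions: MgCl2 (2 equiv), Et3N (4 equiv), (CH2O)n (6 equiv), MeCN, reflux; cold dilute HCl work-up
Reagents that add atoms: paraformaldehyde (formaldehyde unit), C=O
Why: Casnati–Skattebøl ortho-formylation: the magnesium phenoxide delivers formaldehyde through a chelate to C6, the only free carbon ortho to the 5-OH (the other ortho carbon is the ring-fusion atom C4a and C8 is para), and the salicyl alkoxide is oxidised to the aldehyde by hydride transfer to a second formaldehyde, all under non-acidic conditions that the chromene should tolerate.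

Step 4
Reactants: 9 5-hydroxy-7-methoxy-2,2-dimethyl-2H-chromene-6-carbaldehyde; 4 methylmagnesium bromide
Product: 10 6-(1-hydroxyethyl)-7-methoxy-2,2-dimethyl-2H-chromen-5-ol (racemic)
Conditions: MeMgBr (3 equiv), THF, 0 °C; sat. aq NH4Cl, 0 °C; crude product used at once
Reagents that add atoms: methylmagnesium bromide, C[Mg]Br
Why: Grignard 1,2-addition: the first equivalent is consumed by the phenol and the chelated magnesium phenoxide aldehyde then accepts methyl at the formyl carbon, the new carbinol centre arising without control as a racemate, which is immaterial because step 5 oxidises it.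

Step 5
Reactants: 10 6-(1-hydroxyethyl)-7-methoxy-2,2-dimethyl-2H-chromen-5-ol
Product: 11 1-(5-hydroxy-7-methoxy-2,2-dimethyl-2H-chromen-6-yl)ethan-1-one
Conditions: activated MnO2 (15 equiv), CH2Cl2, rt
Reagents that add atoms: none
Why: MnO2 oxidation of a benzylic alcohol: the electron-rich benzylic carbinol should be oxidised selectively to the aryl methyl ketone, whose carbonyl then holds the 5-OH in a hydrogen bond, while the chromene alkene, the methyl ether and the phenol should be left alone under these neutral heterogeneous conditions.

Step 6
Reactants: 11 1-(5-hydroxy-7-methoxy-2,2-dimethyl-2H-chromen-6-yl)ethan-1-one; 12 benzoyl chloride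
Product: 13 1-(5-hydroxy-7-methoxy-2,2-dimethyl-2H-chromen-6-yl)-3-phenylpropane-1,3-dione
Conditions: LiN(SiMe3)2 (4 equiv), THF, −78 to −10 °C; PhCOCl (1.0 equiv), −78 °C to rt; sat. aq NH4Cl
Reagents that add atoms: benzoyl chloride, O=C(Cl)c1ccccc1
Why: Claisen-type C-acylation of a ketone enolate: excess amide base forms the lithium phenoxide-enolate dianion of the ortho-hydroxyacetophenone, whose enolate carbon attacks benzoyl chloride to make the CH2–C(=O)Ph bond, the surplus base holds the product as its diketonate so that no second acylation occurs, any O-benzoate would converge on the same diketone by a Baker–Venkataraman acyl shift, and the buffered work-up avoids the strong acid that would cyclise the product to a flavone.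

**Compound list**

1 | 5,7-dihydroxycoumarin (5,7-dihydroxy-2H-chromen-2-one) | O=C1C=Cc2c(O)cc(O)cc2O1 | starting material
2 | methyl iodide | CI | starting material
3 | 5-hydroxy-7-methoxy-2H-chromen-2-one | COc1cc(O)c2C=CC(=O)Oc2c1 | intermediate
4 | methylmagnesium bromide | C[Mg]Br | starting material
5 | (3Z)-4-(2,6-dihydroxy-4-methoxyphenyl)but-3-en-2-one, present in the flask as its magnesium phenoxide | COc1cc(O)c(/C=C\C(C)=O)c(O)c1 | intermediate
6 | 2-[(1Z)-3-hydroxy-3-methylbut-1-en-1-yl]-5-methoxybenzene-1,3-diol, formed as its magnesium salt and freed on quenching | COc1cc(O)c(/C=C\C(C)(C)O)c(O)c1 | intermediate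
7 | 7-methoxy-2,2-dimethyl-2H-chromen-5-ol | COc1cc(O)c2C=CC(C)(C)Oc2c1 | intermediate
8 | paraformaldehyde (formaldehyde unit) | C=O | starting material
9 | 5-hydroxy-7-methoxy-2,2-dimethyl-2H-chromene-6-carbaldehyde | COc1cc2OC(C)(C)C=Cc2c(O)c1C=O | intermediate
10 | 6-(1-hydroxyethyl)-7-methoxy-2,2-dimethyl-2H-chromen-5-ol (racemic) | COc1cc2OC(C)(C)C=Cc2c(O)c1C(C)O | intermediate
11 | 1-(5-hydroxy-7-methoxy-2,2-dimethyl-2H-chromen-6-yl)ethan-1-one | COc1cc2OC(C)(C)C=Cc2c(O)c1C(C)=O | intermediate
12 | benzoyl chloride | O=C(Cl)c1ccccc1 | starting material
13 | 1-(5-hydroxy-7-methoxy-2,2-dimethyl-2H-chromen-6-yl)-3-phenylpropane-1,3-dione | COc1cc2c(c(O)c1C(=O)CC(=O)c1ccccc1)C=CC(C)(C)O2 | target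

**Step count and risks**

Total step count: 6. Longest linear sequence: 6 steps, from 1 to 13.

Steps most likely to fail:

Step 2. Methyl may add in conjugate fashion at C4, the second addition may stall at the phenoxide-conjugated enone, or the very electron-rich chromenol may oligomerise under acid while the ring closes. The fallback sets out from 3 and comes back to the route at 7. The C3=C4 bond is first hydrogenated (H2, Pd/C, EtOAc) to 5-hydroxy-7-methoxychroman-2-one F1, so that only carbonyl addition remains possible. Excess MeMgBr in THF should then give 2-(3-hydroxy-3-methylbutyl)-5-methoxybenzene-1,3-diol F2. Catalytic TsOH in toluene should cyclodehydrate it to the acid-stable 7-methoxy-2,2-dimethylchroman-5-ol F3, again with either phenol giving the same ring. The alkene is restored last by benzylic dehydrogenation with DDQ in dioxane at reflux, which should give 7 without exposing it to acid.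

Step 1. Site selectivity between the two phenols may be poor, and the monoether may be methylated further. The fallback sets out from methyl iodide 2, used on purchased 2,4,6-trihydroxybenzaldehyde F4 in place of 1, and comes back to the route at 3. In F4 the two ortho hydroxyls are tied up in hydrogen bonds to the formyl group, and the 4-OH, para to the carbonyl, is the most acidic. MeI (1 equiv) with NaHCO3 in DMF should therefore give 2,6-dihydroxy-4-methoxybenzaldehyde F5. Wittig olefination with Ph3P=CHCO2Et in N,N-diethylaniline at reflux should give ethyl (E)-3-(2,6-dihydroxy-4-methoxyphenyl)prop-2-enoate F6. In the hot amine this isomerises to ethyl (Z)-3-(2,6-dihydroxy-4-methoxyphenyl)prop-2-enoate F7, which lactonises onto either of its two equivalent phenols to give 3. The position of the methyl ether is then fixed before the lactone exists.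

Step 4. The ortho-hydroxybenzylic carbinol may lose water through an ortho-quinone methide during quenching, concentration or on the oxidant surface, diverting material to vinylarene and dimers before the ketone is reached. The fallback sets out from 7 and comes back to the route at 11, bypassing both the aldehyde and the carbinol. The phenol is protected (MOMCl, i-Pr2NEt, CH2Cl2) as 7-methoxy-5-(methoxymethoxy)-2,2-dimethyl-2H-chromene F8. Directed ortho-lithiation (n-BuLi, THF, 0 °C) at C6, the carbon lying between the OMOM and OMe groups, should give [7-methoxy-5-(methoxymethoxy)-2,2-dimethyl-2H-chromen-6-yl]lithium F9. Acylation with N-methoxy-N-methylacetamide should give 1-[7-methoxy-5-(methoxymethoxy)-2,2-dimethyl-2H-chromen-6-yl]ethan-1-one F10. Brief treatment with dilute HCl in MeOH at rt should remove the acetal, which is activated by the neighbouring carbonyl, and release 11.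

**Further compounds**

F1 | step 2 | 5-hydroxy-7-methoxychroman-2-one | COc1cc(O)c2CCC(=O)Oc2c1
F2 | step 2 | 2-(3-hydroxy-3-methylbutyl)-5-methoxybenzene-1,3-diol | COc1cc(O)c(CCC(C)(C)O)c(O)c1
F3 | step 2 | 7-methoxy-2,2-dimethylchroman-5-ol | COc1cc(O)c2CCC(C)(C)Oc2c1
F4 | step 1 | 2,4,6-trihydroxybenzaldehyde (purchased) | O=Cc1c(O)cc(O)cc1O
F5 | step 1 | 2,6-dihydroxy-4-methoxybenzaldehyde | COc1cc(O)c(C=O)c(O)c1
F6 | step 1 | ethyl (E)-3-(2,6-dihydroxy-4-methoxyphenyl)prop-2-enoate | CCOC(=O)/C=C/c1c(O)cc(OC)cc1O
F7 | step 1 | ethyl (Z)-3-(2,6-dihydroxy-4-methoxyphenyl)prop-2-enoate | CCOC(=O)/C=C\c1c(O)cc(OC)cc1O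
F8 | step 4 | 7-methoxy-5-(methoxymethoxy)-2,2-dimethyl-2H-chromene | COCOc1cc(OC)cc2OC(C)(C)C=Cc12
F9 | step 4 | [7-methoxy-5-(methoxymethoxy)-2,2-dimethyl-2H-chromen-6-yl]lithium | [Li]c1c(OC)cc2OC(C)(C)C=Cc2c1OCOC
F10 | step 4 | 1-[7-methoxy-5-(methoxymethoxy)-2,2-dimethyl-2H-chromen-6-yl]ethan-1-one | COCOc1c(C(C)=O)c(OC)cc2OC(C)(C)C=Cc12
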